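## Plan
- Numbering: benzoxepine O1, C2–C5, C5a, C6–C9, C9a; ring A is the arene, ring B the oxepine. Retrosynthetic cuts, in order: the silyl ethers and the C4–O angelate ester, the C4–H bond (allylic alcohol back to the enone), then the C5–C5a bond.
- Enabling feature: C5 is bonded to ring A at C5a, carries the exocyclic methylene and sits next to oxygenated C4. This aryl–C(=CH2)–C(O) array is what remains after the aryl carbon of a 4-vinylchroman-4-ol shifts from the carbinol carbon onto the activated vinyl group, so ring B traces back to a pyran.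
- Further cuts: vinyl–C4 (Grignard), C2–H (conjugate reduction of a chromone), O1–C2 (closure of an o-hydroxyaryl ynone), the ynone C–C bond (acetylide plus salicylaldehyde), then the formyl C–C bond and one C–O bond on 2-methylresorcinol.
- Forward: ring A is bought. The pyranone is closed onto it, reduced, vinylated and enlarged by one carbon to ring B. The ester goes on in the penultimate step.
- Stereochemistry: C2 (S) comes from ligand-controlled copper hydride reduction. C4 (R, trans to C2) comes from oxazaborolidine-controlled ketone reduction. The Z alkene comes from angelic acid through a non-isomerising acylation.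

Key step: step 10

Assumption: (S)-DTBM-SEGPHOS is taken to steer copper hydride to the Re face of C2 of the chromone in step 8. If a pilot run shows the opposite sense, the (R) ligand is used and nothing else changes.

## Route

Step 1
Reactants: 1 2-methylresorcinol
Product: 2 1,3-bis(methoxymethoxy)-2-methylbenzene
Conditions: NaH (2.4 equiv), MOMCl (2.4 equiv), DMF, 0 °C to rt
Reagents that add atoms: chloromethyl methyl ether (MOMCl), COCCl
Why: Williamson-type O-alkylation of both phenoxides installs acetals that withstand the organolithium, magnesium and acetylide steps ahead, cannot migrate between neighbouring oxygens and direct the metalation of step 2.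

Step 2
Reactants: 2 1,3-bis(methoxymethoxy)-2-methylbenzene
Product: 5 2,4-bis(methoxymethoxy)-3-methylphenol, via aryllithium 3 (not isolated), via dimethyl arylboronate 4 (not isolated)
Conditions: n-BuLi, TMEDA, THF, 0 °C; B(OMe)3, -78 °C to rt; AcOH, 30% aq H2O2, 0 °C to rt
Reagents that add atoms: hydrogen peroxide, OO
Why: Directed ortho-metalation next to an OMOM group (the two candidate positions are equivalent, and alkoxy groups do not favour lateral lithiation of the methyl group), borate trapping and oxidative boron-to-oxygen 1,2-shift should deliver the phenol in one flask.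

Step 3
Reactants: 5 2,4-bis(methoxymethoxy)-3-methylphenol
Product: 7 2-hydroxy-3,5-bis(methoxymethoxy)-4-methylbenzaldehyde, via salicyl alcohol 6 (not isolated)
Conditions: MgCl2, Et3N, (CH2O)n, MeCN, reflux; brief cold dilute HCl work-up
Reagents that add atoms: formaldehyde (from paraformaldehyde), C=O
Why: In the Casnati–Skattebøl formylation the magnesium phenoxide delivers formaldehyde only ortho to the free OH, here the single open ortho position, which overrides the electronic bias for the other C–H, and a second formaldehyde oxidises the salicyl alcohol by hydride transfer.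

Step 4
Reactants: 7 2-hydroxy-3,5-bis(methoxymethoxy)-4-methylbenzaldehyde; 8 trimethyl[(2-methylbut-3-yn-2-yl)oxy]silane
Product: 10 1-[2-hydroxy-3,5-bis(methoxymethoxy)-4-methylphenyl]-4-methyl-4-(trimethylsilyloxy)pent-2-yn-1-ol (racemic), via lithium acetylide 9 (not isolated)
Conditions: 8 (2.4 equiv), n-BuLi (2.3 equiv), THF, -78 °C; then 7, -78 to 0 °C; aq NH4Cl
Reagents that add atoms: none
Why: Acetylide 1,2-addition to an aldehyde, in which the first equivalent only deprotonates the phenol and the new carbinol centre need not be controlled because step 5 removes it.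

Step 5
Reactants: 10 1-[2-hydroxy-3,5-bis(methoxymethoxy)-4-methylphenyl]-4-methyl-4-(trimethylsilyloxy)pent-2-yn-1-ol
Product: 11 1-[2-hydroxy-3,5-bis(methoxymethoxy)-4-methylphenyl]-4-methyl-4-(trimethylsilyloxy)pent-2-yn-1-one
Conditions: activated MnO2 (excess), CH2Cl2, rt
Reagents that add atoms: none
Why: MnO2 oxidation is selective for the doubly activated benzylic and propargylic alcohol, while the phenol has every ortho and para position blocked against oxidative coupling and becomes hydrogen-bonded to the new ketone.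

Step 6
Reactants: 11 1-[2-hydroxy-3,5-bis(methoxymethoxy)-4-methylphenyl]-4-methyl-4-(trimethylsilyloxy)pent-2-yn-1-one
Product: 13 6,8-dihydroxy-2-(2-hydroxypropan-2-yl)-7-methyl-4H-chromen-4-one, via protected chromone 12 (not isolated)
Conditions: DMAP (20 mol %), DMF, rt; then HCl (3 M in MeOH), 45 °C
Reagents that add atoms: none
Why: DMAP-catalysed 6-endo-dig oxa-Michael cyclisation of the o-alkynoylphenol closes the pyranone while the tertiary oxygen is still masked, which shuts off the 3(2H)-furanone pathway of gamma-hydroxy ynones, and acid-catalysed exchange with methanol then strips the MOM and TMS groups from the acid-stable chromone.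

Step 7
Reactants: 13 6,8-dihydroxy-2-(2-hydroxypropan-2-yl)-7-methyl-4H-chromen-4-one
Product: 15 6,8-bis(tert-butyldimethylsilyloxy)-7-methyl-2-[2-(triethylsilyloxy)propan-2-yl]-4H-chromen-4-one, via bis-TBS chromone 14 (not isolated)
Conditions: TBSCl (2.3 equiv), imidazole (6 equiv), DMF, 0 °C to rt; then TESCl (1.5 equiv), DMAP (0.2 equiv), 40 °C
Reagents that add atoms: tert-butyldimethylsilyl chloride, CC(C)(C)[Si](C)(C)Cl; triethylsilyl chloride, CC[Si](CC)(CC)Cl
Why: Imidazole-promoted silylation caps the two phenols quickly and leaves the tertiary alcohol for the smaller TESCl, giving a fluoride-labile protecting set that blocks the side-chain oxygen from intercepting the cation of step 10.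

Step 8
Reactants: 15 6,8-bis(tert-butyldimethylsilyloxy)-7-methyl-2-[2-(triethylsilyloxy)propan-2-yl]-4H-chromen-4-one
Product: 16 (2S)-6,8-bis(tert-butyldimethylsilyloxy)-7-methyl-2-[2-(triethylsilyloxy)propan-2-yl]chroman-4-one
Conditions: Cu(OAc)2·H2O (3 mol %), (S)-DTBM-SEGPHOS (3.3 mol %), (EtO)2MeSiH (1.5 equiv), t-BuOH (1.5 equiv), toluene, 0 °C
Reagents that add atoms: none
Why: In this asymmetric copper hydride conjugate reduction of a 2-substituted chromone the bisphosphine-ligated hydride adds to the Re face of C2 and sets the S centre, and t-BuOH protonates the copper enolate so that limited silane and low temperature hold the reaction at the ketone.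

Step 9
Reactants: 16 (2S)-6,8-bis(tert-butyldimethylsilyloxy)-7-methyl-2-[2-(triethylsilyloxy)propan-2-yl]chroman-4-one; 17 vinylmagnesium bromide
Product: 18 (2S)-6,8-bis(tert-butyldimethylsilyloxy)-4-ethenyl-7-methyl-2-[2-(triethylsilyloxy)propan-2-yl]chroman-4-ol (both C4 epimers)
Conditions: LaCl3·2LiCl (1.1 equiv), THF, 0 °C; 17 (1.5 equiv), -78 to -30 °C; pH 7 buffer
Reagents that add atoms: none
Why: In this lanthanum-salt-promoted Grignard 1,2-addition the oxophilic salt activates the carbonyl and tempers basicity, so enolisation and the retro-oxa-Michael erosion of C2 are suppressed, and the C4 configuration is irrelevant because step 10 destroys it.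

Step 10
Reactants: 18 (2S)-6,8-bis(tert-butyldimethylsilyloxy)-4-ethenyl-7-methyl-2-[2-(triethylsilyloxy)propan-2-yl]chroman-4-ol
Product: 21 (2S)-7,9-bis(tert-butyldimethylsilyloxy)-8-methyl-5-methylidene-2-[2-(triethylsilyloxy)propan-2-yl]-2,3-dihydro-1-benzoxepin-4(5H)-one, via selanyl ketone 19 (not isolated), via selenoxide 20 (not isolated)
Conditions: PhSeCl (1.15 equiv), AgOTf (1.15 equiv), 2,6-di-tert-butyl-4-methylpyridine (2.5 equiv), CH2Cl2, -78 to -30 °C; then mCPBA (1.2 equiv), -78 to 0 °C
Reagents that add atoms: none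
Why: PhSeOTf (preformed from PhSeCl and AgOTf) turns the vinyl group of 18 into a seleniranium ion, and the ring A carbon C4a (chroman numbering), enriched by O1 in the ortho and the methyl group in the para position, bridges to the internal alkene carbon through a phenonium-like transition state while the carbinol oxygen closes down to the ketone and the hindered pyridine takes the proton, which gives 19 with the new C5–C5a bond. mCPBA then oxidises selenium at -78 °C and selenoxide 20 undergoes syn elimination on warming; its only beta hydrogen is the doubly activated C5–H, so the double bond can only become exocyclic. The closest known chemistry is the selenonium- or halonium-induced semipinacol rearrangement of tertiary allylic alcohols, established for aryl vinyl carbinols and for enlarging 1-vinylcycloalkanols, and aryl migration within a benzo-fused ring is also the normal course of the hypervalent iodine ring expansion of 4-methylidenechromans. Ring B is not made by end-to-end cyclisation: the pyran grows by one carbon through the 1,2-shift (transient 3-exo bridging of the ipso carbon, then rupture of the old C4–C4a bond). No new stereocentre survives, since both C4 epimers of 18 give the same ketone, C5 of 19 is planarised in the elimination and C2 is a spectator. The step needs aryl instead of C3 alkyl migration (secured by the donor-substituted ipso carbon), attack at the alkene instead of the arene (the one free ring position lies between an OTBS group and the quaternary carbon) and a medium that neither ionises the tertiary benzylic allylic alcohol nor enolises the beta-aryloxy ketone towards retro-oxa-Michael opening (secured by the non-nucleophilic buffer, the low temperature and the absence of any stronger base).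

Step 11
Reactants: 21 (2S)-7,9-bis(tert-butyldimethylsilyloxy)-8-methyl-5-methylidene-2-[2-(triethylsilyloxy)propan-2-yl]-2,3-dihydro-1-benzoxepin-4(5H)-one
Product: 22 (2S,4R)-7,9-bis(tert-butyldimethylsilyloxy)-8-methyl-5-methylidene-2-[2-(triethylsilyloxy)propan-2-yl]-2,3,4,5-tetrahydro-1-benzoxepin-4-ol
Conditions: (S)-2-methyl-CBS-oxazaborolidine (0.3 equiv), catecholborane (1.8 equiv), toluene, -78 °C; MeOH, pH 7 buffer
Reagents that add atoms: none
Why: In the Corey–Bakshi–Shibata reduction the alpha-branched aryl-alkenyl side (C5) acts as the large group and C3H2 as the small one, so the (S) catalyst should deliver hydride to the face that gives the 4R (2,4-trans) alcohol, and at -78 °C the catalysed 1,2-pathway outruns conjugate reduction or hydroboration by catecholborane.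

Step 12
Reactants: 22 (2S,4R)-7,9-bis(tert-butyldimethylsilyloxy)-8-methyl-5-methylidene-2-[2-(triethylsilyloxy)propan-2-yl]-2,3,4,5-tetrahydro-1-benzoxepin-4-ol; 23 angelic acid
Product: 25 (2S,4R)-7,9-bis(tert-butyldimethylsilyloxy)-8-methyl-5-methylidene-2-[2-(triethylsilyloxy)propan-2-yl]-2,3,4,5-tetrahydro-1-benzoxepin-4-yl (2Z)-2-methylbut-2-enoate, via mixed anhydride 24 (not isolated)
Conditions: 23 (3 equiv), 2,4,6-trichlorobenzoyl chloride (3 equiv), Et3N (3.3 equiv), toluene, rt; then 22, 75 °C
Reagents that add atoms: none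
Why: Yamaguchi-type mixed-anhydride acylation run without DMAP lets the alcohol attack the less hindered angeloyl carbonyl with no nucleophilic catalyst that could add to the enoate and turn Z into E, and the C4–O bond is untouched so 4R is retained.

Step 13
Reactants: 25 (2S,4R)-7,9-bis(tert-butyldimethylsilyloxy)-8-methyl-5-methylidene-2-[2-(triethylsilyloxy)propan-2-yl]-2,3,4,5-tetrahydro-1-benzoxepin-4-yl (2Z)-2-methylbut-2-enoate
Product: 26 (2S,4R)-7,9-dihydroxy-2-(2-hydroxypropan-2-yl)-8-methyl-5-methylidene-2,3,4,5-tetrahydro-1-benzoxepin-4-yl (2Z)-2-methylbut-2-enoate (CNP0160456.1)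
Conditions: HF·pyridine, pyridine, THF, 0 °C to rt, under argon
Reagents that add atoms: none
Why: Fluoride-driven Si–O cleavage removes both aryl TBS groups and the tertiary TES group, and the pyridine buffer keeps the medium too weakly acidic to ionise the allylic ester or the tertiary alcohol and too weakly basic to form phenoxides that could transacylate or isomerise the angelate.

## Compound list
1 | 2-methylbenzene-1,3-diol (2-methylresorcinol) | Cc1c(O)cccc1O | starting material
2 | 1,3-bis(methoxymethoxy)-2-methylbenzene | COCOc1cccc(OCOC)c1C | intermediate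
3 | [2,4-bis(methoxymethoxy)-3-methylphenyl]lithium | [Li]c1ccc(OCOC)c(C)c1OCOC | intermediate
4 | dimethyl [2,4-bis(methoxymethoxy)-3-methylphenyl]boronate | COB(OC)c1ccc(OCOC)c(C)c1OCOC | intermediate
5 | 2,4-bis(methoxymethoxy)-3-methylphenol | COCOc1ccc(O)c(OCOC)c1C | intermediate
6 | 2-(hydroxymethyl)-4,6-bis(methoxymethoxy)-5-methylphenol | COCOc1cc(CO)c(O)c(OCOC)c1C | intermediate
7 | 2-hydroxy-3,5-bis(methoxymethoxy)-4-methylbenzaldehyde | COCOc1cc(C=O)c(O)c(OCOC)c1C | intermediate
8 | trimethyl[(2-methylbut-3-yn-2-yl)oxy]silane | C#CC(C)(C)O[Si](C)(C)C | starting material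
9 | [3-methyl-3-(trimethylsilyloxy)but-1-yn-1-yl]lithium | [Li]C#CC(C)(C)O[Si](C)(C)C | intermediate
10 | 1-[2-hydroxy-3,5-bis(methoxymethoxy)-4-methylphenyl]-4-methyl-4-(trimethylsilyloxy)pent-2-yn-1-ol (racemic) | COCOc1cc(C(O)C#CC(C)(C)O[Si](C)(C)C)c(O)c(OCOC)c1C | intermediate
11 | 1-[2-hydroxy-3,5-bis(methoxymethoxy)-4-methylphenyl]-4-methyl-4-(trimethylsilyloxy)pent-2-yn-1-one | COCOc1cc(C(=O)C#CC(C)(C)O[Si](C)(C)C)c(O)c(OCOC)c1C | intermediate
12 | 6,8-bis(methoxymethoxy)-7-methyl-2-[2-(trimethylsilyloxy)propan-2-yl]-4H-chromen-4-one | COCOc1cc2c(=O)cc(C(C)(C)O[Si](C)(C)C)oc2c(OCOC)c1C | intermediate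
13 | 6,8-dihydroxy-2-(2-hydroxypropan-2-yl)-7-methyl-4H-chromen-4-one | Cc1c(O)cc2c(=O)cc(C(C)(C)O)oc2c1O | intermediate
14 | 6,8-bis(tert-butyldimethylsilyloxy)-2-(2-hydroxypropan-2-yl)-7-methyl-4H-chromen-4-one | Cc1c(O[Si](C)(C)C(C)(C)C)cc2c(=O)cc(C(C)(C)O)oc2c1O[Si](C)(C)C(C)(C)C | intermediate
15 | 6,8-bis(tert-butyldimethylsilyloxy)-7-methyl-2-[2-(triethylsilyloxy)propan-2-yl]-4H-chromen-4-one | Cc1c(O[Si](C)(C)C(C)(C)C)cc2c(=O)cc(C(C)(C)O[Si](CC)(CC)CC)oc2c1O[Si](C)(C)C(C)(C)C | intermediate
16 | (2S)-6,8-bis(tert-butyldimethylsilyloxy)-7-methyl-2-[2-(triethylsilyloxy)propan-2-yl]chroman-4-one | O=C1C[C@@H](C(C)(C)O[Si](CC)(CC)CC)Oc2c(O[Si](C)(C)C(C)(C)C)c(C)c(O[Si](C)(C)C(C)(C)C)cc21 | intermediate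
17 | vinylmagnesium bromide | C=C[Mg]Br | starting material
18 | (2S)-6,8-bis(tert-butyldimethylsilyloxy)-4-ethenyl-7-methyl-2-[2-(triethylsilyloxy)propan-2-yl]chroman-4-ol (both C4 epimers) | C=CC1(O)C[C@@H](C(C)(C)O[Si](CC)(CC)CC)Oc2c(O[Si](C)(C)C(C)(C)C)c(C)c(O[Si](C)(C)C(C)(C)C)cc21 | intermediate
19 | (2S)-7,9-bis(tert-butyldimethylsilyloxy)-8-methyl-5-[(phenylselanyl)methyl]-2-[2-(triethylsilyloxy)propan-2-yl]-2,3-dihydro-1-benzoxepin-4(5H)-one (C5 epimers) | O=C1C[C@@H](C(C)(C)O[Si](CC)(CC)CC)Oc2c(O[Si](C)(C)C(C)(C)C)c(C)c(O[Si](C)(C)C(C)(C)C)cc2C1C[Se]c1ccccc1 | intermediate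
20 | (2S)-7,9-bis(tert-butyldimethylsilyloxy)-8-methyl-5-[(phenylseleninyl)methyl]-2-[2-(triethylsilyloxy)propan-2-yl]-2,3-dihydro-1-benzoxepin-4(5H)-one | O=C1C[C@@H](C(C)(C)O[Si](CC)(CC)CC)Oc2c(O[Si](C)(C)C(C)(C)C)c(C)c(O[Si](C)(C)C(C)(C)C)cc2C1C[Se](=O)c1ccccc1 | intermediate
21 | (2S)-7,9-bis(tert-butyldimethylsilyloxy)-8-methyl-5-methylidene-2-[2-(triethylsilyloxy)propan-2-yl]-2,3-dihydro-1-benzoxepin-4(5H)-one | C=C1C(=O)C[C@@H](C(C)(C)O[Si](CC)(CC)CC)Oc2c(O[Si](C)(C)C(C)(C)C)c(C)c(O[Si](C)(C)C(C)(C)C)cc21 | intermediate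
22 | (2S,4R)-7,9-bis(tert-butyldimethylsilyloxy)-8-methyl-5-methylidene-2-[2-(triethylsilyloxy)propan-2-yl]-2,3,4,5-tetrahydro-1-benzoxepin-4-ol | C=C1c2cc(O[Si](C)(C)C(C)(C)C)c(C)c(O[Si](C)(C)C(C)(C)C)c2O[C@H](C(C)(C)O[Si](CC)(CC)CC)C[C@H]1O | intermediate
23 | angelic acid, (2Z)-2-methylbut-2-enoic acid | C/C=C(/C)C(=O)O | starting material
24 | (2Z)-2-methylbut-2-enoic 2,4,6-trichlorobenzoic anhydride | C/C=C(/C)C(=O)OC(=O)c1c(Cl)cc(Cl)cc1Cl | intermediate
25 | (2S,4R)-7,9-bis(tert-butyldimethylsilyloxy)-8-methyl-5-methylidene-2-[2-(triethylsilyloxy)propan-2-yl]-2,3,4,5-tetrahydro-1-benzoxepin-4-yl (2Z)-2-methylbut-2-enoate | C=C1c2cc(O[Si](C)(C)C(C)(C)C)c(C)c(O[Si](C)(C)C(C)(C)C)c2O[C@H](C(C)(C)O[Si](CC)(CC)CC)C[C@H]1OC(=O)/C(C)=C\C | intermediate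
26 | (2S,4R)-7,9-dihydroxy-2-(2-hydroxypropan-2-yl)-8-methyl-5-methylidene-2,3,4,5-tetrahydro-1-benzoxepin-4-yl (2Z)-2-methylbut-2-enoate | C=C1c2cc(O)c(C)c(O)c2O[C@H](C(C)(C)O)C[C@H]1OC(=O)/C(C)=C\C | target

## Step count and risks
Total step count: 13. Longest linear sequence: 13 steps (1 to 26). Compounds 8, 17 and 23 are bought.

**Step 10.** The seleniranium ion may be diverted by selenenylation of the arene or by migration of the C3 alkyl bond. The tertiary carbinol may also ionise and dehydrate before the shift takes place. The fallback keeps the same 1,2-aryl shift but triggers it from an epoxide.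
- It sets out from 18. Hydroxyl-directed epoxidation (VO(acac)2 cat., t-BuOOH, toluene, 0 °C) should give the epoxy alcohol (2S)-6,8-bis(tert-butyldimethylsilyloxy)-7-methyl-4-(oxiran-2-yl)-2-[2-(triethylsilyloxy)propan-2-yl]chroman-4-ol F1.
- ZnBr2 in CH2Cl2 opens the oxirane at its internal carbon with aryl migration, the known semipinacol rearrangement of 2,3-epoxy alcohols. This gives the aldol-type (2S)-7,9-bis(tert-butyldimethylsilyloxy)-5-(hydroxymethyl)-8-methyl-2-[2-(triethylsilyloxy)propan-2-yl]-2,3-dihydro-1-benzoxepin-4(5H)-one F2.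
- MsCl and Et3N at -40 °C form the corresponding methanesulfonate F3, which eliminates through the acidic C5–H. The sequence comes back to the route at 21.

**Step 8.** Hydrocupration may be slow at a C2 that bears a tertiary substituent. Facial discrimination may be poor, or reduction may run on to the chromanol. The fallback sets C2 by dynamic kinetic resolution instead.
- It sets out from 15. Hydrogenation (H2, Pd/C, EtOAc) gives racemic 6,8-bis(tert-butyldimethylsilyloxy)-7-methyl-2-[2-(triethylsilyloxy)propan-2-yl]chroman-4-one F4.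
- Noyori-type transfer hydrogenation with RuCl(p-cymene)[(S,S)-TsDPEN], HCO2H/Et3N and added DBU follows. The base racemises C2 by reversible retro-oxa-Michael opening while one enantiomer of the ketone is reduced faster. This should give cis-(2S,4S)-6,8-bis(tert-butyldimethylsilyloxy)-7-methyl-2-[2-(triethylsilyloxy)propan-2-yl]chroman-4-ol F5.
- Dess–Martin oxidation buffered with NaHCO3 comes back to the route at 16.

**Step 11.** Facial selectivity may be poor if the catalyst preference opposes the bias of the seven-membered ring. Conjugate reduction of the s-cis enone may also compete. The fallback uses substrate control followed by inversion.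
- It sets out from 21. Luche reduction (NaBH4, CeCl3·7H2O, MeOH–THF, -78 °C) is run under substrate control, and any trans alcohol formed is 22 itself.
- The cis epimer is (2S,4S)-7,9-bis(tert-butyldimethylsilyloxy)-8-methyl-5-methylidene-2-[2-(triethylsilyloxy)propan-2-yl]-2,3,4,5-tetrahydro-1-benzoxepin-4-ol F6. Mitsunobu esterification with 23 (PPh3, DIAD, toluene, 0 °C) inverts C4 while it installs the angelate. This comes back to the route at 25.

## Further compounds
F1 | step 10 | (2S)-6,8-bis(tert-butyldimethylsilyloxy)-7-methyl-4-(oxiran-2-yl)-2-[2-(triethylsilyloxy)propan-2-yl]chroman-4-ol | OC1(C2CO2)C[C@@H](C(C)(C)O[Si](CC)(CC)CC)Oc2c(O[Si](C)(C)C(C)(C)C)c(C)c(O[Si](C)(C)C(C)(C)C)cc21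
F2 | step 10 | (2S)-7,9-bis(tert-butyldimethylsilyloxy)-5-(hydroxymethyl)-8-methyl-2-[2-(triethylsilyloxy)propan-2-yl]-2,3-dihydro-1-benzoxepin-4(5H)-one | O=C1C[C@@H](C(C)(C)O[Si](CC)(CC)CC)Oc2c(O[Si](C)(C)C(C)(C)C)c(C)c(O[Si](C)(C)C(C)(C)C)cc2C1CO
F3 | step 10 | {(2S)-7,9-bis(tert-butyldimethylsilyloxy)-8-methyl-4-oxo-2-[2-(triethylsilyloxy)propan-2-yl]-2,3,4,5-tetrahydro-1-benzoxepin-5-yl}methyl methanesulfonate | O=C1C[C@@H](C(C)(C)O[Si](CC)(CC)CC)Oc2c(O[Si](C)(C)C(C)(C)C)c(C)c(O[Si](C)(C)C(C)(C)C)cc2C1COS(C)(=O)=O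
F4 | step 8 | racemic 6,8-bis(tert-butyldimethylsilyloxy)-7-methyl-2-[2-(triethylsilyloxy)propan-2-yl]chroman-4-one | O=C1CC(C(C)(C)O[Si](CC)(CC)CC)Oc2c(O[Si](C)(C)C(C)(C)C)c(C)c(O[Si](C)(C)C(C)(C)C)cc21
F5 | step 8 | (2S,4S)-6,8-bis(tert-butyldimethylsilyloxy)-7-methyl-2-[2-(triethylsilyloxy)propan-2-yl]chroman-4-ol | O[C@H]1C[C@@H](C(C)(C)O[Si](CC)(CC)CC)Oc2c(O[Si](C)(C)C(C)(C)C)c(C)c(O[Si](C)(C)C(C)(C)C)cc21
F6 | step 11 | (2S,4S)-7,9-bis(tert-butyldimethylsilyloxy)-8-methyl-5-methylidene-2-[2-(triethylsilyloxy)propan-2-yl]-2,3,4,5-tetrahydro-1-benzoxepin-4-ol | C=C1c2cc(O[Si](C)(C)C(C)(C)C)c(C)c(O[Si](C)(C)C(C)(C)C)c2O[C@H](C(C)(C)O[Si](CC)(CC)CC)C[C@@H]1O
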